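The runs are simulated for substances that don't exist.

The alder flask cannot have slowed for want of partner spent on target: at 190 h it has turned 21.5% of its starting material, which costs 7.17% of the partner charged, far less than was there. So where does the rest of the partner go?

common to all: catalyst 0.0180 M

| flask | starting material | partner | time |
|---|---|---|---|
| alder | 0.600 M | 1.80 M |  |
| maple | 0.240 M | 1.44 M |  |
| birch | 0.900 M | 1.80 M |  |
| ash | 0.600 M | 2.70 M |  |
| elm | 0.600 M | 5.40 M | 190 h |

| run | time / h | [target] / M |
|---|---|---|
| alder run | 14 | 0.077 |
| alder run | 44 | 0.102 |
| alder run | 84 | 0.113 |
| alder run | 130 | 0.119 |
| alder run | 190 | 0.129 |
| maple run | 14 | 0.031 |
| maple run | 44 | 0.040 |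
| maple run | 84 | 0.053 |
| maple run | 130 | 0.055 |
| maple run | 190 | 0.052 |
| birch run | 14 | 0.108 |
| birch run | 44 | 0.143 |
| birch run | 84 | 0.156 |
| birch run | 130 | 0.166 |
| birch run | 190 | 0.167 |
| ash run | 14 | 0.089 |
| ash run | 44 | 0.116 |
| ash run | 84 | 0.125 |
| ash run | 130 | 0.132 |
| ash run | 190 | 0.135 |

(standard deviation of a reading: 0.003 M)

- Overall: starting material + partner -> target, with catalyst as catalyst.
- Constant volume, constant temperature.
- The analysis sees a species whether free or bound.
- "The second partner" is partner.
- An order is taken over about fifteen percent of the charge, up and down.

1. the exponent of [partner] in the starting rate at the charge of the alder run (at the point where two percent of the starting material have become target)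
2. the exponent of [starting material] in the starting rate at the charge of the alder run (at the point where two percent of the starting material have become target) (one fixed amount of target, the same in the runs compared)
3. target in the elm run at 190 h, as a share of the starting material charged
4. which of these the readings show (the catalyst rests as a dimer / the second partner is lost in pairs / the substrate kills the catalyst / the two partners rest in a complex)

I take the reading that partner is lost in pairs and follow one partner molecule. At each moment it stands at a fork. It can make target, at a pace that goes with the partner level once, or it can meet a second partner and be lost, at a pace that goes with that level squared. Its chance of making target, its selectivity in the usual word, is therefore c/(c + partner level), where c is the even-odds level and grows with the starting material present. Early, the partner mostly destroys itself; late, the survivors are used better. If partner goes this way until none remains, the share of starting material turned comes to g·ln(1 + ρ/g), where ρ is partner charged per starting material charged and g is c per starting material.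

The readings agree in direction. Birch has alder's partner but less of it per starting material, 2.00 against 3.00, and ends lower, at 18.6%.

Alder and ash share a starting charge, and ash has 1.50 times the partner. Their mean gap over the shared times, as a share of the charge and divided by the logarithm of that factor, gives 4.69%. This is the share gained for each factor e in partner per starting material, the ladder step.

Put into the rule, it gives elm 24.7%. The weak link is the rule's absolute level: for alder it gives 19.6%, lower than the 21.5% read. So I use a difference instead. Elm has twice ash's partner on the same starting material, and ash reads 22.5% at 190 h. One step of ln(2) upward gives 25.7%, and that is my figure.

The forecast commits to orders of 1 in partner and 1.2 in starting material, to "the second partner is lost in pairs", and to 25% for elm, a little below my figure, holding that “Conversion creeps up roughly as log(time)”.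

The elm flask gives 25.9% at 190 h, with orders 1.0 and 1.2, and the readings show that the second partner is lost in pairs.

    catalyst + starting material ⇌ catalyst-substrate complex, settled at all times (0.1830 M⁻¹)
    catalyst-substrate complex + partner → target + catalyst + by-product (7.704 M⁻¹ h⁻¹)
    2 partner → lost reagent (0.1984 M⁻¹ h⁻¹)

A fit in which the two partners rest in a complex puts elm at 37.1%, higher than the flask, so a result up there is what would have overturned this picture. Maple holds twice alder's partner per starting material, so one step of ln(2) from alder's reading at 190 h puts maple at 24.7% at that time. The maple run reads 21.7% at 190 h, lower than the step by 3.0 percentage points.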